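**Target:** CNP0207009.2 = (6R)-3-[(3E)-4-methyl-6-(2,6,6-trimethylcyclohex-1-en-1-yl)hex-3-en-1-yl]-6-[(3R)-5-oxooxolan-3-yl]-5,6-dihydro-2H-pyran-2-one (17)

## Retrosynthetic overview

1. 17 ⇒ sp2–sp3 bond between pyranone C3 and the side-chain CH2 (B-alkyl Suzuki–Miyaura): iodo bis-lactone 15 + monocyclic diene 5.
2. 5 ⇒ Wittig methylenation of allylic phosphonium salt 4 ⇒ ring A closed by proton-initiated cation–olefin monocyclization of the acyclic farnesyl phosphonium salt 3 (from farnesyl bromide 1), as in the cyclase step on the polyprenyl chain.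
3. 15 ⇒ δ-lactonization of a δ-hydroxy α-iodo enoate (ester cis to the carbinol chain) ⇐ ynoate 12 ⇐ epoxide 9 + ethyl propiolate 10.
4. 9 ⇒ translactonization/epoxide closure of tosylate 8 ⇐ trans-selective photochemical hydroxymethylation of the chiral-pool butenolide 6, which supplies both stereocentres.
5. Ring order: cyclohexene (step 2, side-chain branch); γ-lactone in its final connectivity (step 6); δ-lactone (step 8); the two halves are joined in step 9.

Assumption: the SMILES is read as the (6R)-pyranone/(3R)-oxolanone diastereomer named above, and one step ends with one isolated product (stages run in the same flask appear as non-isolated intermediates).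

## Route

Step 1
Reactants: 1 (2E,6E)-farnesyl bromide
Product: 3 [(2E,6E)-3,7,11-trimethyldodeca-2,6,10-trien-1-yl]triphenylphosphonium trifluoromethanesulfonate, via phosphonium bromide 2 (not isolated)
Conditions: PPh3 (1.05 equiv), MeCN, 25 °C, 16 h; then CF3SO3Na (aq)/CH2Cl2
Reagents that add atoms: triphenylphosphine, c1ccc(cc1)P(c1ccccc1)c1ccccc1; sodium trifluoromethanesulfonate, [Na+].[O-]S(=O)(=O)C(F)(F)F
Why: SN2 quaternisation of the primary allylic bromide by the phosphine (phosphonium salt formation) keeps both E-alkenes, and anion metathesis removes bromide so that no oxidisable or nucleophilic halide is present in the acid of step 2.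

Step 2
Reactants: 3
Product: 4 [(2E)-3-methyl-5-(2,6,6-trimethylcyclohex-1-en-1-yl)pent-2-en-1-yl]triphenylphosphonium trifluoromethanesulfonate
Conditions: CF3SO3H (3 equiv), CH2Cl2/MeNO2 (4:1), −40 → 0 °C, 1 h; NaHCO3 (aq); recrystallisation
Reagents that add atoms: none
Why: Proposed new method: a Brønsted-acid cation–olefin monocyclization in which Markovnikov protonation of the terminal trisubstituted alkene, 6-endo attack by the central alkene and E1 loss of a proton close the cyclohexene ring as in the terpene-cyclase step, while the cationic phosphonium on the allylic carbon keeps the 2,3-alkene from being protonated or from attacking the ring cation (either would place two positive charges 1,3 to each other), so the cascade should stop after one ring and the ring alkene can equilibrate to the tetrasubstituted isomer; the closest known reactions are the strong-acid cyclizations of pseudoionone to β-ionone and of geranyl phenyl sulfone to β-cyclogeranyl phenyl sulfone, and no stereocentre is formed while the 2E-alkene is untouched.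

Step 3
Reactants: 4
Product: 5 1,3,3-trimethyl-2-[(3E)-3-methylhexa-3,5-dien-1-yl]cyclohex-1-ene
Conditions: KOt-Bu (1.2 equiv), (CH2O)n (5 equiv), THF, 0 → 25 °C
Reagents that add atoms: formaldehyde (from paraformaldehyde), C=O
Why: Wittig methylenation of the semi-stabilised allylic ylide, generated in the presence of formaldehyde, gives a terminal alkene, so no new geometry arises and the existing E-alkene is kept.

Step 4
Reactants: 6 (5S)-5-(hydroxymethyl)furan-2(5H)-one
Product: 7 [(2S)-5-oxo-2,5-dihydrofuran-2-yl]methyl 4-methylbenzenesulfonate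
Conditions: TsCl (1.2 equiv), pyridine, CH2Cl2, 0 °C
Reagents that add atoms: 4-toluenesulfonyl chloride, Cc1ccc(cc1)S(=O)(=O)Cl
Why: Sulfonylation of the primary alcohol (tosylate formation) installs the leaving group for the later epoxide closure without touching the stereocentre.

Step 5
Reactants: 7
Product: 8 [(2S,3R)-3-(hydroxymethyl)-5-oxooxolan-2-yl]methyl 4-methylbenzenesulfonate
Conditions: hν (350 nm, Pyrex), Ph2CO (0.2 equiv), degassed MeOH, 20 °C
Reagents that add atoms: methanol, CO
Why: Benzophenone-sensitised photochemical hydroxymethylation (Giese-type conjugate addition of the hydroxymethyl radical from methanol) takes place at the butenolide β-carbon on the face anti to the tosyloxymethyl group, which sets the new (R) centre trans to the existing (S) centre.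

Step 6
Reactants: 8
Product: 9 (4R)-4-[(2S)-oxiran-2-yl]oxolan-2-one
Conditions: NaH (1.05 equiv), THF (0.05 M), −20 → 0 °C
Reagents that add atoms: none
Why: The primary alkoxide attacks the lactone carbonyl (intramolecular transesterification, a translactonization through a bicyclic tetrahedral intermediate) to give the γ-lactone connectivity of the target, and the secondary alkoxide so released closes the epoxide by intramolecular Williamson displacement of tosylate; neither stereocentre is touched, and direct tetrahydrofuran formation is disfavoured because it would need a trans-fused 5/5 bicycle.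

Step 7
Reactants: 9; 10 ethyl propiolate
Product: 12 ethyl (5R)-5-hydroxy-5-[(3R)-5-oxooxolan-3-yl]pent-2-ynoate, via lithium acetylide 11 (not isolated)
Conditions: 10 (1.5 equiv), n-BuLi (1.5 equiv), THF, −78 °C; BF3·OEt2 (1.5 equiv); then 9, −78 °C, 1 h; NH4Cl (aq)
Reagents that add atoms: none
Why: Yamaguchi–Hirao alkynylation, in which the BF3-activated terminal epoxide is opened at its CH2 by the stabilised lithium acetylide faster than the acetylide adds to the lactone at −78 °C; the carbinol centre is the untouched epoxide carbon (S becomes R only through the change in substituent priority).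

Step 8
Reactants: 12
Product: 15 (6R)-3-iodo-6-[(3R)-5-oxooxolan-3-yl]-5,6-dihydro-2H-pyran-2-one, via vinylstannane 13 (not isolated), via iodo hydroxy ester 14 (not isolated)
Conditions: Pd(PPh3)4 (3 mol%), Bu3SnH (1.1 equiv), THF, 0 °C; then I2 (1.2 equiv), 0 °C; then PPTS (0.2 equiv), toluene, 70 °C
Reagents that add atoms: iodine, [I][I]
Why: Pd-catalysed syn-hydrostannation of the ynoate places tin on the α-carbon, iododestannylation proceeds with retention, and the enoate so formed has its ester cis to the hydroxyalkyl chain and closes by acid-catalysed δ-lactonization with loss of ethanol, a step that also funnels any translactonized isomer into the bis-lactone.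

Step 9
Reactants: 5; 15
Product: 17 (6R)-3-[(3E)-4-methyl-6-(2,6,6-trimethylcyclohex-1-en-1-yl)hex-3-en-1-yl]-6-[(3R)-5-oxooxolan-3-yl]-5,6-dihydro-2H-pyran-2-one, via alkylborane 16 (not isolated)
Conditions: 5 (1.4 equiv), 9-BBN-H (1.4 equiv), THF, 0 → 25 °C; then 15, PdCl2(dppf) (5 mol%), AsPh3 (5 mol%), Cs2CO3 (2 equiv), DMF/THF/H2O, 25 °C; pH 4 work-up
Reagents that add atoms: none
Why: Chemoselective anti-Markovnikov hydroboration of the monosubstituted diene terminus followed by B-alkyl Suzuki–Miyaura coupling with the α-iodo enoate forms the sp3–sp2 bond without touching either stereocentre or the E-alkene.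

## Compound list

1 | (2E,6E)-farnesyl bromide [(2E,6E)-1-bromo-3,7,11-trimethyldodeca-2,6,10-triene] | CC(C)=CCC/C(C)=C/CC/C(C)=C/CBr | starting material
2 | [(2E,6E)-3,7,11-trimethyldodeca-2,6,10-trien-1-yl]triphenylphosphonium bromide | CC(C)=CCC/C(C)=C/CC/C(C)=C/C[P+](c1ccccc1)(c1ccccc1)c1ccccc1.[Br-] | intermediate (not isolated)
3 | [(2E,6E)-3,7,11-trimethyldodeca-2,6,10-trien-1-yl]triphenylphosphonium trifluoromethanesulfonate | CC(C)=CCC/C(C)=C/CC/C(C)=C/C[P+](c1ccccc1)(c1ccccc1)c1ccccc1.[O-]S(=O)(=O)C(F)(F)F | intermediate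
4 | [(2E)-3-methyl-5-(2,6,6-trimethylcyclohex-1-en-1-yl)pent-2-en-1-yl]triphenylphosphonium trifluoromethanesulfonate | CC1=C(CC/C(C)=C/C[P+](c2ccccc2)(c2ccccc2)c2ccccc2)C(C)(C)CCC1.[O-]S(=O)(=O)C(F)(F)F | intermediate
5 | 1,3,3-trimethyl-2-[(3E)-3-methylhexa-3,5-dien-1-yl]cyclohex-1-ene | CC1=C(CC/C(C)=C/C=C)C(C)(C)CCC1 | intermediate
6 | (5S)-5-(hydroxymethyl)furan-2(5H)-one | OC[C@H]1OC(=O)C=C1 | starting material
7 | [(2S)-5-oxo-2,5-dihydrofuran-2-yl]methyl 4-methylbenzenesulfonate | Cc1ccc(cc1)S(=O)(=O)OC[C@H]1OC(=O)C=C1 | intermediate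
8 | [(2S,3R)-3-(hydroxymethyl)-5-oxooxolan-2-yl]methyl 4-methylbenzenesulfonate | Cc1ccc(cc1)S(=O)(=O)OC[C@H]1OC(=O)C[C@@H]1CO | intermediate
9 | (4R)-4-[(2S)-oxiran-2-yl]oxolan-2-one | O=C1C[C@H](CO1)[C@H]1CO1 | intermediate
10 | ethyl propiolate | CCOC(=O)C#C | starting material
11 | ethyl 3-lithiopropiolate | [Li]C#CC(=O)OCC | intermediate (not isolated)
12 | ethyl (5R)-5-hydroxy-5-[(3R)-5-oxooxolan-3-yl]pent-2-ynoate | CCOC(=O)C#CC[C@@H](O)[C@H]1COC(=O)C1 | intermediate
13 | ethyl (2E,5R)-5-hydroxy-5-[(3R)-5-oxooxolan-3-yl]-2-(tributylstannyl)pent-2-enoate | CCOC(=O)/C(=C\C[C@@H](O)[C@H]1COC(=O)C1)[Sn](CCCC)(CCCC)CCCC | intermediate (not isolated)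
14 | ethyl (2E,5R)-5-hydroxy-2-iodo-5-[(3R)-5-oxooxolan-3-yl]pent-2-enoate | CCOC(=O)/C(=C\C[C@@H](O)[C@H]1COC(=O)C1)I | intermediate (not isolated)
15 | (6R)-3-iodo-6-[(3R)-5-oxooxolan-3-yl]-5,6-dihydro-2H-pyran-2-one | IC1=CC[C@H]([C@H]2COC(=O)C2)OC1=O | intermediate
16 | 9-[(3E)-4-methyl-6-(2,6,6-trimethylcyclohex-1-en-1-yl)hex-3-en-1-yl]-9-borabicyclo[3.3.1]nonane | CC1=C(CC/C(C)=C/CCB2C3CCCC2CCC3)C(C)(C)CCC1 | intermediate (not isolated)
17 | (6R)-3-[(3E)-4-methyl-6-(2,6,6-trimethylcyclohex-1-en-1-yl)hex-3-en-1-yl]-6-[(3R)-5-oxooxolan-3-yl]-5,6-dihydro-2H-pyran-2-one | CC1=C(CC/C(C)=C/CCC2=CC[C@H]([C@H]3COC(=O)C3)OC2=O)C(C)(C)CCC1 | target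

## Step count and risk

Total step count: 9 (steps 1–3 side chain, steps 4–8 bis-lactone, step 9 union).
Longest linear sequence: 6 steps (6 → 7 → 8 → 9 → 12 → 15 → 17).

The three steps most likely to fail:

The first is the ring A closure of step 2. It is a new substrate class for a cation–olefin cyclization; it may be sluggish, or it may give a mixture of ring-alkene isomers that does not crystallise clean. The fallback replaces the phosphonium stop-group and the Wittig step by sulfone chemistry; it sets out from 1 and comes back to the route at 5. Bromide 1 is treated with PhSO2Na in DMF to give farnesyl phenyl sulfone F1. F1 is cyclized with concentrated H2SO4 in AcOH, the conditions of the β-cyclogeranyl sulfone synthesis, with the sulfone-deactivated allylic alkene expected to hold the cascade at the monocyclic stage, to give monocyclic allylic sulfone F2. F2 is lithiated with n-BuLi at −78 °C and alkylated with ICH2SiMe3 to give β-silyl sulfone F3. Fluoride (Bu4NF, THF) then eliminates silyl and sulfinate to give diene 5.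

The second is the alkynylation of step 7. The BF3-activated epoxide sits next to a γ-lactone, so the acetylide may add to the lactone or the Lewis acid may trigger acyl migration. The fallback removes the lactone before the alkynylation and closes both lactones at the end; it sets out from 8 and comes back to the route at 15, so it also no longer depends on step 6. Alcohol 8 is silylated (t-BuMe2SiCl, imidazole) to silyl ether F4. K2CO3 in MeOH opens the lactone to the methyl ester, and the alkoxide closes the epoxide to give epoxy ester F5. Alkynylation with 10 under the conditions of step 7 gives hydroxy ynoate diester F6. Hydrostannation and iodination as in step 8 give stannane F7 and then iodo enoate diester F8. TsOH in MeOH, then toluene at 70 °C, removes the silyl group and closes the γ- and δ-lactones to give 15.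

The third is the coupling of step 9. Aqueous carbonate may open the two lactones, or the alkylborane may transfer slowly. The fallback delivers the side chain as an organozinc under base-free Negishi conditions; it sets out from 16 (made from 5 as in step 9) and comes back to the route at 17. Borane 16 is cleaved with I2 and NaOMe to homoallylic iodide F9. Zinc insertion (Zn dust, LiCl, THF) gives alkylzinc iodide F10. Coupling of F10 with 15 under Pd(PPh3)4 catalysis in THF at 25 °C gives 17.

## Further compounds

F1 | step 2 | [(2E,6E)-3,7,11-trimethyldodeca-2,6,10-trien-1-yl]sulfonylbenzene (farnesyl phenyl sulfone) | CC(C)=CCC/C(C)=C/CC/C(C)=C/CS(=O)(=O)c1ccccc1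
F2 | step 2 | {[(2E)-3-methyl-5-(2,6,6-trimethylcyclohex-1-en-1-yl)pent-2-en-1-yl]sulfonyl}benzene | CC1=C(CC/C(C)=C/CS(=O)(=O)c2ccccc2)C(C)(C)CCC1
F3 | step 2 | trimethyl[(3E)-4-methyl-2-(phenylsulfonyl)-6-(2,6,6-trimethylcyclohex-1-en-1-yl)hex-3-en-1-yl]silane (racemic at C2) | C[Si](C)(C)CC(/C=C(C)/CCC1=C(C)CCCC1(C)C)S(=O)(=O)c1ccccc1
F4 | step 7 | [(2S,3R)-3-({[tert-butyl(dimethyl)silyl]oxy}methyl)-5-oxooxolan-2-yl]methyl 4-methylbenzenesulfonate | Cc1ccc(cc1)S(=O)(=O)OC[C@H]1OC(=O)C[C@@H]1CO[Si](C)(C)C(C)(C)C
F5 | step 7 | methyl (3R)-4-{[tert-butyl(dimethyl)silyl]oxy}-3-[(2S)-oxiran-2-yl]butanoate | COC(=O)C[C@H](CO[Si](C)(C)C(C)(C)C)[C@H]1CO1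
F6 | step 7 | 1-ethyl 8-methyl (5R,6R)-6-({[tert-butyl(dimethyl)silyl]oxy}methyl)-5-hydroxyoct-2-ynedioate | CCOC(=O)C#CC[C@@H](O)[C@@H](CO[Si](C)(C)C(C)(C)C)CC(=O)OC
F7 | step 7 | 1-ethyl 8-methyl (2E,5R,6R)-6-({[tert-butyl(dimethyl)silyl]oxy}methyl)-5-hydroxy-2-(tributylstannyl)oct-2-enedioate | CCOC(=O)/C(=C\C[C@@H](O)[C@@H](CO[Si](C)(C)C(C)(C)C)CC(=O)OC)[Sn](CCCC)(CCCC)CCCC
F8 | step 7 | 1-ethyl 8-methyl (2E,5R,6R)-6-({[tert-butyl(dimethyl)silyl]oxy}methyl)-5-hydroxy-2-iodooct-2-enedioate | CCOC(=O)/C(=C\C[C@@H](O)[C@@H](CO[Si](C)(C)C(C)(C)C)CC(=O)OC)I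
F9 | step 9 | 2-[(3E)-6-iodo-3-methylhex-3-en-1-yl]-1,3,3-trimethylcyclohex-1-ene | CC1=C(CC/C(C)=C/CCI)C(C)(C)CCC1
F10 | step 9 | [(3E)-4-methyl-6-(2,6,6-trimethylcyclohex-1-en-1-yl)hex-3-en-1-yl]zinc iodide | CC1=C(CC/C(C)=C/CC[Zn]I)C(C)(C)CCC1
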